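From the noon run to the dusk run the mean resting [G] climbs from 0.0425 M to 0.0598 M, while the mean [Q], with each Q holding two G, climbs from 0.00893 M to 0.0176 M. That is a factor of 1.97 in [Q], and the square of the factor in [G] is 1.98. Both runs read flat from 1.33 h on, so two G and one Q appear to stand in balance, and [Q] over the square of [G], read here as 4.93 M⁻¹, is the pairing quotient, an apparent equilibrium constant.

| flask | G | remark | time |
|---|---|---|---|
| noon | 0.10 M | run made earlier |  |
| dusk | 0.15 M | run made earlier |  |
| flask | 0.20 M |  | 20 h |

- noon (time / h: Q / %, G / %): 1.33: 18.8, 44.0; 2.00: 17.6, 41.4; 3.00: 18.9, 42.2; 5.00: 16.8, 42.5; 6.00: 17.5, 43.0; 10.0: 17.3, 42.3; 15.0: 18.1, 42.2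
- dusk (time / h: Q / %, G / %): 1.33: 24.0, 40.2; 2.00: 24.1, 40.2; 3.00: 23.5, 40.3; 5.00: 23.3, 39.3; 6.00: 23.0, 40.1; 10.0: 22.8, 39.3; 15.0: 23.5, 39.8

(each reading ± 0.5 percentage points)

- a species is counted by the G in it: one Q counts as two
- the earlier runs were read with a standard deviation of 0.5 percentage points
- a reading or a percentage of Q counts all its forms, free or not
- the reaction counts as stopped when no species that holds the G changes by six tenths of a point or more over the second half of the time

- which holds at 20 h: what has brought the reaction to rest, or that it has not come to rest (all of G has reacted / it is still moving / forward and back rates have come level)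
- how much Q there is at 20 h, in percent of the G charged

The readings also leave a gap: in these runs an unseen share of the charge stands at about 0.926 times [G]. The charge of the flask must equal [G], plus that share, plus two G for each Q, and this gives [G] as the charge divided by a sum that itself contains [G]: one, plus the share, plus two times the quotient times [G]. Starting from the dusk [G], this gives 0.0795 M; put back, it gives 0.0738 M, and further rounds close on 0.0750 M. This reckoning therefore expects balance in the flask, as 20 h is longer than 1.33 h, with 27.7% of Q. The forecast, holding that “All of this points to equilibrium rather than exhaustion”, says forward and back rates have come level and gives 27.7% of Q, between 26.6% and 28.9%.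

At 20 h the flask stands thus: forward and back rates have come level; it holds 40.9% of Q, and that Q includes 22.9% as crystals X.

    2 G ⇌ Q (K = 4.90 M⁻¹, k = 0.0600 M⁻¹ min⁻¹)
    G ⇌ Z (K = 0.950, k = 0.0180 min⁻¹)
    X ⇌ Q, rate k3*(cs3 - [Q]) while solid is left; crystals form when [Q] > cs3 (solubility = 18.0 mM, k = 0.760 min⁻¹)

The relaxation half-life of two G and dissolved Q, by this step alone at the asked time, is 0.431 h, shorter than the 20 h of the flask. Set on the flask's 30.3% of G, the quotient places 18.1% of the charge in dissolved Q, and the crystals X stand beside that. In a neighbouring flask charged with 0.050 M, the same balance gives 0.0232 M of G and 10.6% of Q. As computed, that neighbouring flask holds 10.4% of Q, with X at 0%.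

All runs are simulated for an exercise; noise was put on by code.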